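The target is a 2,5-diaryl-3,4-dimethyloxolan-3-ol (O1, C2–C5; C3 is the tertiary carbinol). The oxolane is opened at O1–C5, and the oxygens on C2 and C3 are traced to a Z-C2=C3 alkene, leaving a homoallylic alcohol. Its two benzylic C–C bonds, C2–C3 and C4–C5, are made in one pot. A lithiated benzyl carbamate (C2) is borylated by a (Z)-but-2-en-2-ylboronate (C3, C4, both methyls). A 1,2-metallate shift forms C2–C3 and an α-aryl allylboronate, which adds through C4 to an aryl aldehyde (C5). The step exploits the C3(CH3)–C4(CH3) unit flanked by the aryl-bearing ring carbons C2 and C5.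

Key step: step 2

Assumption: the configurationally labile lithio carbamate is taken to equilibrate to its (R)-epimer under the (S,S)-bis(oxazoline) ligand; if the sense is the opposite, the (R,R)-ligand is used and nothing else changes.

Step 1
Reactants: 1 [4-(benzyloxy)-3-methoxyphenyl]methanol
Product: 2 4-(benzyloxy)-3-methoxybenzyl N,N-diisopropylcarbamate
Conditions: NaH, iPr2NCOCl, THF, 0 °C to reflux
Reagents that add atoms: N,N-diisopropylcarbamoyl chloride, CC(C)N(C(C)C)C(Cl)=O
Why: O-Carbamoylation of the sodium alkoxide should give the carbamate that later directs benzylic lithiation and serves as the leaving group; no stereocentre is formed.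

Step 2
Reactants: 2 4-(benzyloxy)-3-methoxybenzyl N,N-diisopropylcarbamate; 3 (Z)-2-(but-2-en-2-yl)-4,4,5,5-tetramethyl-1,3,2-dioxaborolane; 4 4-(benzyloxy)-3-methoxybenzaldehyde
Product: 9 (1S,2S,3Z)-1,4-bis[4-(benzyloxy)-3-methoxyphenyl]-2,3-dimethylbut-3-en-1-ol, via lithio carbamate 5 (not isolated), via boronate complex 6 (not isolated), via allylboronate 7 (not isolated), via borate ester 8 (not isolated)
Conditions: s-BuLi, (S,S)-iPr-BOX [2,2'-(propane-2,2-diyl)bis((4S)-4-isopropyl-4,5-dihydrooxazole)], toluene, −78 °C; then 3, −78 °C to rt; then 4, rt to 40 °C; then H2O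
Reagents that add atoms: none
Why: The ligand-bound (R)-lithio carbamate 5 is borylated by 3 with retention to give boronate complex 6, whose butenyl group migrates from boron to carbon with inversion and loss of the carbamate (lithiation–borylation), forming C2–C3 of the oxolane and the α-aryl allylboronate 7. Allylboration of 4 by 7 through a closed six-membered chair transition state then forms C4–C5 and gives borate 8, hydrolysed to 9; the closest known reaction type is the one-pot lithiation–borylation–allylboration of lithiated carbamates, alkenylboronic esters and aldehydes. No ring is closed in this step. The carbinol centre C5 and the methyl-bearing centre C4 are set anti by the E-crotyl-type geometry of 7 (aldehyde aryl equatorial), and their absolute sense is relayed from the boron-bearing carbon of 7. The step needs γ-selective, Z-selective allyl transfer, which the β-methyl group and the pinacol ester should secure by forcing the α-aryl group pseudo-axial (avoiding 1,2-allylic strain), so that the (R)-boronate gives the (1S,2S,3Z) product. It also needs configurational integrity of 5, for which the chiral bis(oxazoline) ligand and −78 °C are relied on.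

Step 3
Reactants: 9 (1S,2S,3Z)-1,4-bis[4-(benzyloxy)-3-methoxyphenyl]-2,3-dimethylbut-3-en-1-ol
Product: 10 (1R,2S,3R,4S)-1,4-bis[4-(benzyloxy)-3-methoxyphenyl]-2,3-dimethylbutane-1,2,4-triol
Conditions: OsO4 (cat.), NMO, acetone/H2O, 0 °C to rt
Reagents that add atoms: osmium tetroxide (OsO4), O=[Os](=O)(=O)=O; N-methylmorpholine N-oxide, C[N+]1([O-])CCOCC1; water, O
Why: Upjohn dihydroxylation adds both oxygens syn to the Z-alkene, and 1,3-allylic strain with the cis aryl group should hold the allylic C–H in the alkene plane so that osmium attacks the methyl-bearing face anti to the CH(OH)Ar group, which sets C2 and C3 of the oxolane.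

Step 4
Reactants: 10 (1R,2S,3R,4S)-1,4-bis[4-(benzyloxy)-3-methoxyphenyl]-2,3-dimethylbutane-1,2,4-triol
Product: 11 (2R,3S,4R,5S)-2,5-bis[4-(benzyloxy)-3-methoxyphenyl]-3,4-dimethyloxolan-3-ol
Conditions: CSA (cat.), CH2Cl2, 0 °C
Reagents that add atoms: none
Why: Acid-catalysed SN1 cycloetherification should ionise the C5 benzylic alcohol (the C2 carbinol is deactivated by the adjacent tertiary hydroxyl) and the C2 hydroxyl closes the five-membered ring, the C5 aryl group settling trans to the C4 methyl and on the face opposite to the C2 aryl group under kinetic and thermodynamic control.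

Step 5
Reactants: 11 (2R,3S,4R,5S)-2,5-bis[4-(benzyloxy)-3-methoxyphenyl]-3,4-dimethyloxolan-3-ol
Product: 12 (2R,3S,4R,5S)-2,5-bis(4-hydroxy-3-methoxyphenyl)-3,4-dimethyloxolan-3-ol
Conditions: H2 (1 atm), Pd/C, EtOAc, rt
Reagents that add atoms: none
Why: Hydrogenolysis of the two aryl benzyl ethers should free the phenols without touching the four stereocentres, the ring benzylic C–O bonds being cleaved more slowly than O-benzyl ethers.

Compound list
1 | [4-(benzyloxy)-3-methoxyphenyl]methanol | COc1cc(CO)ccc1OCc1ccccc1 | starting material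
2 | 4-(benzyloxy)-3-methoxybenzyl N,N-diisopropylcarbamate | COc1cc(COC(=O)N(C(C)C)C(C)C)ccc1OCc1ccccc1 | intermediate
3 | (Z)-2-(but-2-en-2-yl)-4,4,5,5-tetramethyl-1,3,2-dioxaborolane (methyl groups cis) | C/C=C(\C)B1OC(C)(C)C(C)(C)O1 | starting material
4 | 4-(benzyloxy)-3-methoxybenzaldehyde | COc1cc(C=O)ccc1OCc1ccccc1 | starting material
5 | (R)-[4-(benzyloxy)-3-methoxyphenyl][(diisopropylcarbamoyl)oxy]methyllithium (ligand-bound lithio carbamate) | COc1cc([C@H](OC(=O)N(C(C)C)C(C)C)[Li])ccc1OCc1ccccc1 | intermediate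
6 | lithium [(R)-[4-(benzyloxy)-3-methoxyphenyl][(diisopropylcarbamoyl)oxy]methyl][(Z)-but-2-en-2-yl](pinacolato)borate | [Li+].COc1cc([C@H](OC(=O)N(C(C)C)C(C)C)[B-]2(OC(C)(C)C(C)(C)O2)/C(C)=C/C)ccc1OCc1ccccc1 | intermediate
7 | 2-{(1R,2E)-1-[4-(benzyloxy)-3-methoxyphenyl]-2-methylbut-2-en-1-yl}-4,4,5,5-tetramethyl-1,3,2-dioxaborolane | COc1cc([C@H](B2OC(C)(C)C(C)(C)O2)/C(C)=C/C)ccc1OCc1ccccc1 | intermediate
8 | 2-{[(1S,2S,3Z)-1,4-bis[4-(benzyloxy)-3-methoxyphenyl]-2,3-dimethylbut-3-en-1-yl]oxy}-4,4,5,5-tetramethyl-1,3,2-dioxaborolane | COc1cc([C@@H](OB2OC(C)(C)C(C)(C)O2)[C@@H](C)/C(C)=C\c2ccc(OCc3ccccc3)c(OC)c2)ccc1OCc1ccccc1 | intermediate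
9 | (1S,2S,3Z)-1,4-bis[4-(benzyloxy)-3-methoxyphenyl]-2,3-dimethylbut-3-en-1-ol | COc1cc([C@@H](O)[C@@H](C)/C(C)=C\c2ccc(OCc3ccccc3)c(OC)c2)ccc1OCc1ccccc1 | intermediate
10 | (1R,2S,3R,4S)-1,4-bis[4-(benzyloxy)-3-methoxyphenyl]-2,3-dimethylbutane-1,2,4-triol | COc1cc([C@@H](O)[C@@H](C)[C@](C)(O)[C@H](O)c2ccc(OCc3ccccc3)c(OC)c2)ccc1OCc1ccccc1 | intermediate
11 | (2R,3S,4R,5S)-2,5-bis[4-(benzyloxy)-3-methoxyphenyl]-3,4-dimethyloxolan-3-ol | COc1cc([C@H]2O[C@H](c3ccc(OCc4ccccc4)c(OC)c3)[C@@](C)(O)[C@@H]2C)ccc1OCc1ccccc1 | intermediate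
12 | (2R,3S,4R,5S)-2,5-bis(4-hydroxy-3-methoxyphenyl)-3,4-dimethyloxolan-3-ol | COc1cc([C@H]2O[C@H](c3ccc(O)c(OC)c3)[C@@](C)(O)[C@@H]2C)ccc1O | target

Total step count: 5. Longest linear sequence: 5 steps (1 → 2 → 9 → 10 → 11 → 12).

Steps most likely to fail

Risk 1, step 2. The benzylic organolithium 5 may epimerise before or during borylation, and the allyl transfer may not place the aryl group cleanly pseudo-axial. Either erodes the enantiomeric purity, because the E-alkene product carries the mirror-image carbinol and methine centres. The fallback sets out from aldehyde 4 and rejoins the route at boronate complex 6. Enantioselective 1,2-borylation of 4 (CuCl, chiral bisphosphine, B2pin2, MeOH) should give (R)-[4-(benzyloxy)-3-methoxyphenyl](4,4,5,5-tetramethyl-1,3,2-dioxaborolan-2-yl)methanol F1. This is carbamoylated directly (iPr2NCOCl, base) to the configurationally stable (R)-[4-(benzyloxy)-3-methoxyphenyl](4,4,5,5-tetramethyl-1,3,2-dioxaborolan-2-yl)methyl N,N-diisopropylcarbamate F2. (Z)-But-2-en-2-yllithium F3, made from (E)-2-bromobut-2-ene and t-BuLi at −78 °C, is then added to the boron of F2. This gives the same complex 6 without a free benzylic carbanion, and 6 goes on to 7, 8 and 9 as in the main route after warming and addition of 4.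

Risk 2, step 4. Ionisation may compete at the C2 carbinol next to the tertiary alcohol, causing loss of configuration at C2 or a pinacol-type 1,2-shift. Prolonged acid may also reopen the product ring at O1–C2. The fallback sets out from 9 and comes back at 11. Acetylation of 9 (Ac2O, DMAP) gives (1S,2S,3Z)-1,4-bis[4-(benzyloxy)-3-methoxyphenyl]-2,3-dimethylbut-3-en-1-yl acetate F4. Dihydroxylation as in step 3 gives (1S,2R,3S,4R)-1,4-bis[4-(benzyloxy)-3-methoxyphenyl]-3,4-dihydroxy-2,3-dimethylbutyl acetate F5. A catalytic Lewis acid (Sc(OTf)3, CH2Cl2, −40 °C) then ionises only the benzylic acetate, a far better nucleofuge than either free hydroxyl, and the C2 hydroxyl closes the ring to 11.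

Risk 3, step 3. Facial discrimination by the allylic stereocentre may be insufficient, or the homoallylic hydroxyl may deliver the oxidant to the wrong face. The fallback sets out from 9, bypasses the triol and comes back at 11. Z-to-E isomerisation (PhSSPh cat., hν) gives (1S,2S,3E)-1,4-bis[4-(benzyloxy)-3-methoxyphenyl]-2,3-dimethylbut-3-en-1-ol F6. Reagent-controlled Shi epoxidation, with the ketone enantiomer that gives the (2S,3S)-oxirane, affords (1S,2R)-1-[4-(benzyloxy)-3-methoxyphenyl]-2-{(2S,3S)-3-[4-(benzyloxy)-3-methoxyphenyl]-2-methyloxiran-2-yl}propan-1-ol F7. Invertive 5-endo opening of the benzylic epoxide carbon by the carbinol oxygen (CSA cat., CH2Cl2, −20 °C) then forms O1–C2 and leaves the C3 hydroxyl, giving 11.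

Further compounds
F1 | step 2 | (R)-[4-(benzyloxy)-3-methoxyphenyl](4,4,5,5-tetramethyl-1,3,2-dioxaborolan-2-yl)methanol | COc1cc([C@H](O)B2OC(C)(C)C(C)(C)O2)ccc1OCc1ccccc1
F2 | step 2 | (R)-[4-(benzyloxy)-3-methoxyphenyl](4,4,5,5-tetramethyl-1,3,2-dioxaborolan-2-yl)methyl N,N-diisopropylcarbamate | COc1cc([C@H](OC(=O)N(C(C)C)C(C)C)B2OC(C)(C)C(C)(C)O2)ccc1OCc1ccccc1
F3 | step 2 | (Z)-but-2-en-2-yllithium | C/C=C(\C)[Li]
F4 | step 4 | (1S,2S,3Z)-1,4-bis[4-(benzyloxy)-3-methoxyphenyl]-2,3-dimethylbut-3-en-1-yl acetate | COc1cc([C@@H](OC(C)=O)[C@@H](C)/C(C)=C\c2ccc(OCc3ccccc3)c(OC)c2)ccc1OCc1ccccc1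
F5 | step 4 | (1S,2R,3S,4R)-1,4-bis[4-(benzyloxy)-3-methoxyphenyl]-3,4-dihydroxy-2,3-dimethylbutyl acetate | COc1cc([C@@H](OC(C)=O)[C@@H](C)[C@](C)(O)[C@H](O)c2ccc(OCc3ccccc3)c(OC)c2)ccc1OCc1ccccc1
F6 | step 3 | (1S,2S,3E)-1,4-bis[4-(benzyloxy)-3-methoxyphenyl]-2,3-dimethylbut-3-en-1-ol | COc1cc([C@@H](O)[C@@H](C)/C(C)=C/c2ccc(OCc3ccccc3)c(OC)c2)ccc1OCc1ccccc1
F7 | step 3 | (1S,2R)-1-[4-(benzyloxy)-3-methoxyphenyl]-2-{(2S,3S)-3-[4-(benzyloxy)-3-methoxyphenyl]-2-methyloxiran-2-yl}propan-1-ol | COc1cc([C@@H](O)[C@@H](C)[C@]2(C)O[C@H]2c2ccc(OCc3ccccc3)c(OC)c2)ccc1OCc1ccccc1
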